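**Plan**

1. Retrosynthetic cuts, in order: the three O‑benzyl groups; C4=O back to C4–OH; the aryl ether bond O1–C8a of ring C; C4–C4a (aryllithium plus aldehyde); C8a–F back to C8a–Br; N–CH3; piperidine N1–C6 and C2–C3 (N‑sulfinyl aldimine plus 4‑chlorobutyl Grignard reagent).
2. Forward: ring A is bought as a benzaldehyde, the piperidine ring is built on its formyl carbon, the chiral C2–C3–C4 chain is joined at C4a, ring C is closed last through O1–C8a, then C4 is oxidised and the phenols are unmasked.
3. Enabling feature: on ring A, C6 (piperidine) and C8a (ring oxygen) are para, and C5–O and C7–O flank C6. The ring A precursor left by the O1–C8a cut therefore has a local twofold axis through C6 and C8a, the two carbons next to the C8a fluorine are equivalent, and only the 6‑substituted isomer can form.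
4. Fluorine at C8a acidifies those two carbons for the lithiation that attaches the chain at C4a and is then the leaving group; the C2 hydroxyl reaches C8a through a six‑membered transition state.
5. Stereochemistry: piperidine C2 (S) comes from (R)‑tert‑butanesulfinamide in the Grignard addition; flavanone C2 (S) comes from asymmetric hydrogenation of a beta‑keto ester with RuCl2[(R)‑BINAP] and is kept because the ring closure breaks no bond at C2.
6. Helpers: Br blocks the para position during the double SNAr of step 1 and is then exchanged for F; C4 stays at the alcohol level during ring closure (no enolisable ketone) and is oxidised in step 12; the benzyl ethers come off in step 13.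

Key step: step 11

Remark: flavanone numbering (O1, C2, C3, C4, C4a, C5 to C8, C8a) is used for these atoms also in the precursors; compounds 17, 18 and 19 are carried as mixtures of C4 epimers, because this center becomes the carbonyl in step 12.

**Route**

Step 1
Reactants: 1 4-bromo-2,6-difluorobenzaldehyde
Product: 2 2,6-bis(benzyloxy)-4-bromobenzaldehyde
Conditions: BnOH (2.3 equiv), NaH (2.2 equiv), THF/DMF, 0 °C to rt
Reagents that add atoms: benzyl alcohol, OCc1ccccc1
Why: Double SNAr, in which both fluorines are ortho to the formyl group and are displaced by benzyloxide much faster than the para bromine, which stays as a placeholder that keeps the para position free of oxygen.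

Step 2
Reactants: 2 2,6-bis(benzyloxy)-4-bromobenzaldehyde; 3 (R)-2-methylpropane-2-sulfinamide
Product: 4 (R)-N-[(E)-(2,6-bis(benzyloxy)-4-bromophenyl)methylidene]-2-methylpropane-2-sulfinamide
Conditions: Ti(OEt)4 (2 equiv), THF, 60 °C
Reagents that add atoms: none
Why: Condensation of the aldehyde with the sulfinamide (N-sulfinyl imine formation) is driven by Ti(OEt)4, which activates the hindered carbonyl and scavenges the water.

Step 3
Reactants: 4 (R)-N-[(E)-(2,6-bis(benzyloxy)-4-bromophenyl)methylidene]-2-methylpropane-2-sulfinamide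
Product: 6 (2S)-2-[2,6-bis(benzyloxy)-4-bromophenyl]-1-[(R)-tert-butylsulfinyl]piperidine, via open-chain sulfinamide 5 (not isolated)
Conditions: ClCH2CH2CH2CH2MgBr (from 1-bromo-4-chlorobutane, Mg, THF), toluene, −78 to 0 °C; then KOt-Bu, THF, 0 °C to rt; aq. NH4Cl
Reagents that add atoms: 4-chlorobutylmagnesium bromide, ClCCCC[Mg]Br
Why: Grignard addition to the N-sulfinyl aldimine in a non-coordinating solvent proceeds through a six-membered chelate with magnesium on the sulfinyl oxygen, so the (R)-sulfinyl group should direct the alkyl group to the face that gives the S carbon, and the sulfinamide anion then closes the piperidine by 6-exo-tet N-alkylation of the chloride.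

Step 4
Reactants: 6 (2S)-2-[2,6-bis(benzyloxy)-4-bromophenyl]-1-[(R)-tert-butylsulfinyl]piperidine
Product: 8 (2S)-2-[2,6-bis(benzyloxy)-4-bromophenyl]-1-methylpiperidine, via secondary amine 7 (not isolated)
Conditions: HCl (4 M in dioxane), MeOH, 0 °C to rt; evaporate; then aq. CH2O, NaBH(OAc)3, Et3N, ClCH2CH2Cl, rt; aq. NaHCO3
Reagents that add atoms: formaldehyde, C=O
Why: Acidic methanolysis cleaves the N–S bond of the auxiliary and reductive amination with formaldehyde (iminium formation, then hydride transfer from NaBH(OAc)3) methylates the nitrogen without touching the adjacent stereocenter.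

Step 5
Reactants: 8 (2S)-2-[2,6-bis(benzyloxy)-4-bromophenyl]-1-methylpiperidine
Product: 10 (2S)-2-[2,6-bis(benzyloxy)-4-fluorophenyl]-1-methylpiperidine, via aryllithium 9 (not isolated)
Conditions: n-BuLi, THF, −78 °C; then (PhSO2)2NF, −78 °C to rt; aq. NH4Cl
Reagents that add atoms: N-fluorobenzenesulfonimide, O=S(=O)(N(F)S(=O)(=O)c1ccccc1)c1ccccc1
Why: Bromine–lithium exchange outruns deprotonation at −78 °C and the aryllithium is trapped by the electrophilic N–F reagent (electrophilic fluorination), which converts the para placeholder into the fluorine that later directs lithiation and serves as leaving group.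

Step 6
Reactants: 11 1-[4-(benzyloxy)phenyl]ethan-1-one
Product: 12 ethyl 3-[4-(benzyloxy)phenyl]-3-oxopropanoate
Conditions: NaH (2.2 equiv), (EtO)2CO, toluene, reflux; AcOH work-up
Reagents that add atoms: diethyl carbonate, CCOC(=O)OCC
Why: Crossed Claisen condensation of the methyl ketone enolate with diethyl carbonate is driven to completion by deprotonation of the beta-keto ester product.

Step 7
Reactants: 12 ethyl 3-[4-(benzyloxy)phenyl]-3-oxopropanoate
Product: 13 ethyl (3S)-3-[4-(benzyloxy)phenyl]-3-hydroxypropanoate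
Conditions: H2 (50 atm), RuCl2[(R)-BINAP] (0.5 mol %), EtOH, 50 °C
Reagents that add atoms: none
Why: Noyori asymmetric hydrogenation, in which the beta-keto ester chelates ruthenium and hydride is delivered to the carbonyl face selected by (R)-BINAP, should set the S carbinol that becomes C2 of the flavanone, while aryl benzyl ethers are inert to this catalyst.

Step 8
Reactants: 13 ethyl (3S)-3-[4-(benzyloxy)phenyl]-3-hydroxypropanoate
Product: 14 ethyl (3S)-3-[4-(benzyloxy)phenyl]-3-[(tert-butyldimethylsilyl)oxy]propanoate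
Conditions: t-BuMe2SiCl, imidazole, DMF, rt
Reagents that add atoms: tert-butyldimethylsilyl chloride, CC(C)(C)[Si](C)(C)Cl
Why: Imidazole-promoted silylation (silyl ether protection) masks the carbinol so that it survives hydride reduction and the aryllithium addition.

Step 9
Reactants: 14 ethyl (3S)-3-[4-(benzyloxy)phenyl]-3-[(tert-butyldimethylsilyl)oxy]propanoate
Product: 15 (3S)-3-[4-(benzyloxy)phenyl]-3-[(tert-butyldimethylsilyl)oxy]propanal
Conditions: i-Bu2AlH (1.1 equiv), CH2Cl2, −78 °C; aq. potassium sodium tartrate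
Reagents that add atoms: none
Why: Partial reduction of the ester with i-Bu2AlH at −78 °C stops at the tetrahedral aluminium hemiacetal, which collapses to the aldehyde only on work-up, and the silyl-protected stereocenter is untouched.

Step 10
Reactants: 10 (2S)-2-[2,6-bis(benzyloxy)-4-fluorophenyl]-1-methylpiperidine; 15 (3S)-3-[4-(benzyloxy)phenyl]-3-[(tert-butyldimethylsilyl)oxy]propanal
Product: 18 (1S)-1-[4-(benzyloxy)phenyl]-3-{2,4-bis(benzyloxy)-6-fluoro-3-[(2S)-1-methylpiperidin-2-yl]phenyl}propane-1,3-diol (C3 epimers), via aryllithium 16 (not isolated), via silyl ether 17 (not isolated)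
Conditions: n-BuLi, THF, −78 °C; add 15, −78 °C; then Bu4NF (2.5 equiv), −78 °C to rt; aq. NH4Cl
Reagents that add atoms: none
Why: Directed ortho-lithiation removes one of the two equivalent ring hydrogens of 10 that lie between fluorine and a benzyloxy group (the most acidic C–H in the molecule), the 2-fluoroaryllithium is stable at −78 °C and adds to the aldehyde (1,2-addition, both C4 epimers are used), and fluoride then cleaves the silyl ether to free the C2 hydroxyl.

Step 11
Reactants: 18 (1S)-1-[4-(benzyloxy)phenyl]-3-{2,4-bis(benzyloxy)-6-fluoro-3-[(2S)-1-methylpiperidin-2-yl]phenyl}propane-1,3-diol (C3 epimers)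
Product: 19 (2S)-5,7-bis(benzyloxy)-2-[4-(benzyloxy)phenyl]-6-[(2S)-1-methylpiperidin-2-yl]-3,4-dihydro-2H-chromen-4-ol (C4 epimers)
Conditions: KN(SiMe3)2 (2.5 equiv), 18-crown-6, THF, 60 °C, under argon; aq. NH4Cl
Reagents that add atoms: none
Why: KN(SiMe3)2 converts 18 into the dialkoxide, and the C2 alkoxide adds to the fluorine-bearing C8a to give a cyclohexadienyl (Meisenheimer-type) anion whose charge on C4a, C6 and C8 is offset inductively by the C5 and C7 oxygens, after which fluoride is lost and ring A rearomatises. The closest known reaction type is the intramolecular SNAr etherification of non-activated 2-fluorophenyl alkanols to chromans with potassium bases. Ring C closes in the 6-exo-trig mode (addition–elimination at an aromatic carbon) by forming the O1–C8a bond. No stereocenter is created: C2 keeps its S configuration because the C2–O bond is never broken, the piperidine center carries no acidic hydrogen, and the C4 carbinol mixture is erased in step 12. The step needs chemoselectivity between the two alkoxides and regioselectivity on ring A, and the substrate secures both, since the C4 alkoxide could only form a four-membered ring and fluorine marks C8a as the only carbon that can be substituted. Holding C4 at the alcohol level removes the enolisable ketone, so neither retro-aldol cleavage, dehydration to a chalcone nor base-induced opening of a flavanone can erode C2.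

Step 12
Reactants: 19 (2S)-5,7-bis(benzyloxy)-2-[4-(benzyloxy)phenyl]-6-[(2S)-1-methylpiperidin-2-yl]-3,4-dihydro-2H-chromen-4-ol (C4 epimers)
Product: 20 (2S)-5,7-bis(benzyloxy)-2-[4-(benzyloxy)phenyl]-6-[(2S)-1-methylpiperidin-2-yl]-2,3-dihydro-4H-chromen-4-one
Conditions: Dess–Martin periodinane, pyridine, CH2Cl2, 0 °C to rt
Reagents that add atoms: none
Why: Dess–Martin oxidation converts both C4 epimers of the benzylic carbinol into the ketone under buffered conditions without strong base, so the flavanone is formed without enolate-driven opening of ring C and C2 stays S.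

Step 13
Reactants: 20 (2S)-5,7-bis(benzyloxy)-2-[4-(benzyloxy)phenyl]-6-[(2S)-1-methylpiperidin-2-yl]-2,3-dihydro-4H-chromen-4-one
Product: 21 (2S)-5,7-dihydroxy-2-(4-hydroxyphenyl)-6-[(2S)-1-methylpiperidin-2-yl]-2,3-dihydro-4H-chromen-4-one
Conditions: H2 (1 atm), Pd/C (10%), EtOAc/MeOH, rt
Reagents that add atoms: none
Why: Hydrogenolysis of the three aryl benzyl ethers on palladium is faster than cleavage of the cyclic benzylic C2–O1 and C–N bonds or reduction of the hydrogen-bonded C4 ketone, so neutral conditions should unmask the three phenols and give the target with both stereocenters intact.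

**Compound list**

1 | 4-bromo-2,6-difluorobenzaldehyde | O=Cc1c(F)cc(Br)cc1F | starting material
2 | 2,6-bis(benzyloxy)-4-bromobenzaldehyde | O=Cc1c(OCc2ccccc2)cc(Br)cc1OCc1ccccc1 | intermediate
3 | (R)-2-methylpropane-2-sulfinamide | CC(C)(C)[S@@](=O)N | starting material
4 | (R)-N-[(E)-(2,6-bis(benzyloxy)-4-bromophenyl)methylidene]-2-methylpropane-2-sulfinamide | CC(C)(C)[S@@](=O)/N=C/c1c(OCc2ccccc2)cc(Br)cc1OCc1ccccc1 | intermediate
5 | (R)-N-[(1S)-1-(2,6-bis(benzyloxy)-4-bromophenyl)-5-chloropentyl]-2-methylpropane-2-sulfinamide (not isolated; N-magnesium salt in the flask) | CC(C)(C)[S@@](=O)N[C@@H](CCCCCl)c1c(OCc2ccccc2)cc(Br)cc1OCc1ccccc1 | intermediate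
6 | (2S)-2-[2,6-bis(benzyloxy)-4-bromophenyl]-1-[(R)-tert-butylsulfinyl]piperidine | CC(C)(C)[S@@](=O)N1CCCC[C@H]1c1c(OCc2ccccc2)cc(Br)cc1OCc1ccccc1 | intermediate
7 | (2S)-2-[2,6-bis(benzyloxy)-4-bromophenyl]piperidine (not isolated; hydrochloride in the flask) | N1CCCC[C@H]1c1c(OCc2ccccc2)cc(Br)cc1OCc1ccccc1 | intermediate
8 | (2S)-2-[2,6-bis(benzyloxy)-4-bromophenyl]-1-methylpiperidine | CN1CCCC[C@H]1c1c(OCc2ccccc2)cc(Br)cc1OCc1ccccc1 | intermediate
9 | {3,5-bis(benzyloxy)-4-[(2S)-1-methylpiperidin-2-yl]phenyl}lithium (not isolated) | CN1CCCC[C@H]1c1c(OCc2ccccc2)cc([Li])cc1OCc1ccccc1 | intermediate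
10 | (2S)-2-[2,6-bis(benzyloxy)-4-fluorophenyl]-1-methylpiperidine | CN1CCCC[C@H]1c1c(OCc2ccccc2)cc(F)cc1OCc1ccccc1 | intermediate
11 | 1-[4-(benzyloxy)phenyl]ethan-1-one | CC(=O)c1ccc(OCc2ccccc2)cc1 | starting material
12 | ethyl 3-[4-(benzyloxy)phenyl]-3-oxopropanoate | CCOC(=O)CC(=O)c1ccc(OCc2ccccc2)cc1 | intermediate
13 | ethyl (3S)-3-[4-(benzyloxy)phenyl]-3-hydroxypropanoate | CCOC(=O)C[C@H](O)c1ccc(OCc2ccccc2)cc1 | intermediate
14 | ethyl (3S)-3-[4-(benzyloxy)phenyl]-3-[(tert-butyldimethylsilyl)oxy]propanoate | CCOC(=O)C[C@H](O[Si](C)(C)C(C)(C)C)c1ccc(OCc2ccccc2)cc1 | intermediate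
15 | (3S)-3-[4-(benzyloxy)phenyl]-3-[(tert-butyldimethylsilyl)oxy]propanal | O=CC[C@H](O[Si](C)(C)C(C)(C)C)c1ccc(OCc2ccccc2)cc1 | intermediate
16 | {2,4-bis(benzyloxy)-6-fluoro-3-[(2S)-1-methylpiperidin-2-yl]phenyl}lithium (not isolated) | CN1CCCC[C@H]1c1c(OCc2ccccc2)cc(F)c([Li])c1OCc1ccccc1 | intermediate
17 | (3S)-1-{2,4-bis(benzyloxy)-6-fluoro-3-[(2S)-1-methylpiperidin-2-yl]phenyl}-3-[4-(benzyloxy)phenyl]-3-[(tert-butyldimethylsilyl)oxy]propan-1-ol (C1 epimers; not isolated, lithium alkoxide in the flask) | CN1CCCC[C@H]1c1c(OCc2ccccc2)cc(F)c(C(O)C[C@H](O[Si](C)(C)C(C)(C)C)c2ccc(OCc3ccccc3)cc2)c1OCc1ccccc1 | intermediate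
18 | (1S)-1-[4-(benzyloxy)phenyl]-3-{2,4-bis(benzyloxy)-6-fluoro-3-[(2S)-1-methylpiperidin-2-yl]phenyl}propane-1,3-diol (C3 epimers) | CN1CCCC[C@H]1c1c(OCc2ccccc2)cc(F)c(C(O)C[C@H](O)c2ccc(OCc3ccccc3)cc2)c1OCc1ccccc1 | intermediate
19 | (2S)-5,7-bis(benzyloxy)-2-[4-(benzyloxy)phenyl]-6-[(2S)-1-methylpiperidin-2-yl]-3,4-dihydro-2H-chromen-4-ol (C4 epimers) | CN1CCCC[C@H]1c1c(OCc2ccccc2)cc2c(c1OCc1ccccc1)C(O)C[C@@H](c1ccc(OCc3ccccc3)cc1)O2 | intermediate
20 | (2S)-5,7-bis(benzyloxy)-2-[4-(benzyloxy)phenyl]-6-[(2S)-1-methylpiperidin-2-yl]-2,3-dihydro-4H-chromen-4-one | CN1CCCC[C@H]1c1c(OCc2ccccc2)cc2c(c1OCc1ccccc1)C(=O)C[C@@H](c1ccc(OCc3ccccc3)cc1)O2 | intermediate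
21 | (2S)-5,7-dihydroxy-2-(4-hydroxyphenyl)-6-[(2S)-1-methylpiperidin-2-yl]-2,3-dihydro-4H-chromen-4-one | CN1CCCC[C@H]1c1c(O)cc2c(c1O)C(=O)C[C@@H](c1ccc(O)cc1)O2 | target

**Count**

Total steps: 13. Longest linear sequence: 9 steps (steps 1 to 5 and 10 to 13); the aldehyde branch (steps 6 to 9) joins at step 10.

**Steps most likely to fail**

Step 11 (key step). What may go wrong: addition of the alkoxide to the electron-rich ring, which has no ortho or para acceptor, is slow, so that degradation of the dialkoxide or intermolecular substitution competes with ring closure. Fallback: the C4 carbonyl is put in place first so that it activates C8a. The fallback sets out from 17 (isolated by leaving out Bu4NF in step 10). Dess–Martin oxidation gives (3S)-1-{2,4-bis(benzyloxy)-6-fluoro-3-[(2S)-1-methylpiperidin-2-yl]phenyl}-3-[4-(benzyloxy)phenyl]-3-[(tert-butyldimethylsilyl)oxy]propan-1-one F1. HF·pyridine in THF gives (3S)-1-{2,4-bis(benzyloxy)-6-fluoro-3-[(2S)-1-methylpiperidin-2-yl]phenyl}-3-[4-(benzyloxy)phenyl]-3-hydroxypropan-1-one F2. Exactly one equivalent of KN(SiMe3)2 in THF at −78 to −20 °C deprotonates the hydroxyl, and the alkoxide displaces the fluorine ortho to the carbonyl (activated SNAr). This gives 20 directly, where the route is rejoined, and step 12 falls away. The low temperature and the single equivalent of base are meant to keep retro-aldol cleavage and enolate formation behind the ring closure.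

Step 5. What may go wrong: proton capture by the aryllithium, or transfer of a sulfonyl group from the N–F reagent in place of fluorine, which leaves material that is hard to separate. Fallback: bromine is kept and ring C is closed by copper catalysis in place of SNAr. The fallback sets out from 8. Iodination with N-iodosuccinimide and CF3CO2H in MeCN (the two equivalent positions next to bromine are the only activated ring positions) gives (2S)-2-[2,6-bis(benzyloxy)-4-bromo-3-iodophenyl]-1-methylpiperidine F3. Iodine–magnesium exchange with i-PrMgCl·LiCl in THF at −20 °C (iodine exchanges much faster than bromine) and addition to 15 give (3S)-1-{2,4-bis(benzyloxy)-6-bromo-3-[(2S)-1-methylpiperidin-2-yl]phenyl}-3-[4-(benzyloxy)phenyl]-3-[(tert-butyldimethylsilyl)oxy]propan-1-ol F4. Bu4NF gives (1S)-1-[4-(benzyloxy)phenyl]-3-{2,4-bis(benzyloxy)-6-bromo-3-[(2S)-1-methylpiperidin-2-yl]phenyl}propane-1,3-diol F5. Intramolecular Ullmann etherification (CuI, 3,4,7,8-tetramethyl-1,10-phenanthroline, Cs2CO3, toluene, 100 °C) forms O1–C8a and gives 19, where the route is rejoined.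

Step 13. What may go wrong: over-reduction alongside O-debenzylation, that is hydrogenolysis of the benzylic C2–O1 bond (opening of ring C) or of the benzylic C–N bond, or reduction of the C4 carbonyl. Fallback: Lewis-acid debenzylation in place of hydrogenolysis. The fallback sets out from 20: BCl3 with pentamethylbenzene as benzyl cation scavenger in CH2Cl2 at −78 °C gives 21 directly; no new compound is made (F0).

**Further compounds**

F1 | step 11 | (3S)-1-{2,4-bis(benzyloxy)-6-fluoro-3-[(2S)-1-methylpiperidin-2-yl]phenyl}-3-[4-(benzyloxy)phenyl]-3-[(tert-butyldimethylsilyl)oxy]propan-1-one | CN1CCCC[C@H]1c1c(OCc2ccccc2)cc(F)c(C(=O)C[C@H](O[Si](C)(C)C(C)(C)C)c2ccc(OCc3ccccc3)cc2)c1OCc1ccccc1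
F2 | step 11 | (3S)-1-{2,4-bis(benzyloxy)-6-fluoro-3-[(2S)-1-methylpiperidin-2-yl]phenyl}-3-[4-(benzyloxy)phenyl]-3-hydroxypropan-1-one | CN1CCCC[C@H]1c1c(OCc2ccccc2)cc(F)c(C(=O)C[C@H](O)c2ccc(OCc3ccccc3)cc2)c1OCc1ccccc1
F3 | step 5 | (2S)-2-[2,6-bis(benzyloxy)-4-bromo-3-iodophenyl]-1-methylpiperidine | CN1CCCC[C@H]1c1c(OCc2ccccc2)cc(Br)c(I)c1OCc1ccccc1
F4 | step 5 | (3S)-1-{2,4-bis(benzyloxy)-6-bromo-3-[(2S)-1-methylpiperidin-2-yl]phenyl}-3-[4-(benzyloxy)phenyl]-3-[(tert-butyldimethylsilyl)oxy]propan-1-ol (C1 epimers) | CN1CCCC[C@H]1c1c(OCc2ccccc2)cc(Br)c(C(O)C[C@H](O[Si](C)(C)C(C)(C)C)c2ccc(OCc3ccccc3)cc2)c1OCc1ccccc1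
F5 | step 5 | (1S)-1-[4-(benzyloxy)phenyl]-3-{2,4-bis(benzyloxy)-6-bromo-3-[(2S)-1-methylpiperidin-2-yl]phenyl}propane-1,3-diol (C3 epimers) | CN1CCCC[C@H]1c1c(OCc2ccccc2)cc(Br)c(C(O)C[C@H](O)c2ccc(OCc3ccccc3)cc2)c1OCc1ccccc1
F0 | step 13 | none | none
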